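The data are calculated with constants of no real substance; the scatter is artificial.

The constants worth reading from these runs are not rate constants of named steps but two quantities of the curve: a plateau, and how much of the gap to it survives an interval. The flasks and readings are these:

| setting | cedar | elm | maple | south-east | north | south-west |
|---|---|---|---|---|---|---|
| starting complex | 1 M | 1 M | 1 M | 1.0 M | 1.0 M | 1.0 M |
| incoming ligand | 0.68 M | 1.6 M | 2.6 M | 0.800 M | 2.50 M | 3.00 M |
| remark | run made earlier | run made earlier | run made earlier |  |  |  |
| time |  |  |  | 2.5 h | 2.5 h | 2.5 h |

| run | time / min | complex with one exchanged / % |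
|---|---|---|
| cedar | 6.00 | 1.9 |
| cedar | 15.0 | 5.7 |
| cedar | 30.0 | 9.8 |
| cedar | 80.0 | 20.0 |
| elm | 20.0 | 15.9 |
| elm | 40.0 | 25.8 |
| elm | 60.0 | 32.2 |
| elm | 80.0 | 38.7 |
| maple | 20.0 | 23.1 |
| maple | 40.0 | 37.2 |
| maple | 60.0 | 44.7 |
| maple | 80.0 | 52.2 |

(each reading ± 0.5 percentage points)

- the numbers in the tables scatter by 0.5 percentage points (one standard deviation)
- a reading or a percentage of complex with one exchanged counts all its forms, free or not

1. complex with one exchanged at the end, in percent of the starting complex charged, for each flask in turn (south-east, north, south-west)

Working with what is left rather than what is made, take the maple run, whose readings at 40.0 min and at twice that time stand at 37.2 % and 52.2 %. The second rise over the first is 0.403. This gap ratio, the fraction of the distance to the plateau still open after each equal interval, puts the plateau at a reading of 62.3 %.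

The ladder follows. On one rung the gap in the maple run halves in 30.5 min, a relaxation half-life read from the readings. The first maple reading, taken as the fraction not yet exchanged, gives a half-life of 52.8 min at the start, a slower rung. The top rung is the asked 150 min, far longer, and over it the gap shrinks to 3.32 % of its opening size.

Carried to north, whose [incoming ligand] lies near maple's, this reckoning of mine gives 60.3 %. The forecast, by another route, gives 34 %, 59 % and 60 % for south-east, north and south-west, saying that at the two high charges “the product sits near its maximum”.

The flasks give 32.2 %, 58.6 % and 61.5 %.

    starting complex + incoming ligand ⇌ leaving ligand + complex with one exchanged (K = 1.35, k = 1.39 × 10⁻⁴ M⁻¹ s⁻¹)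
    complex with one exchanged + incoming ligand ⇌ leaving ligand + complex with two exchanged (K = 1.03, k = 6.23 × 10⁻⁶ M⁻¹ s⁻¹)
    complex with two exchanged + incoming ligand ⇌ leaving ligand + complex with three exchanged (K = 1.10, k = 1.66 × 10⁻⁴ M⁻¹ s⁻¹)
    starting complex ⇌ dormant form (K = 0.590, k = 0.00229 s⁻¹)
    starting complex + complex with one exchanged ⇌ idle adduct, settled at all times (K = 0.629 M⁻¹)
    crystals ⇌ complex with one exchanged, rate k6*(cs6 - [complex with one exchanged]) while solid is left; crystals form when [complex with one exchanged] > cs6 (solubility = 0.560 M, k = 0.00721 s⁻¹)

Over its second 1.25 h, north rises from 49.1 % to 58.6 %, a gap ratio of 0.193 and an apparent plateau of 60.9 %. South-west, from 54.0 % to 61.5 %, gives 0.140 and 62.7 %. In north, free complex with one exchanged has a half-life of 12 h by the forward second exchange alone at the concentrations as charged, long against the 2.5 h of the run, and complex with two exchanged stands at 1.97 % at the end of the run. After 25.0 h, which that half-life does not outlast, north holds 34.5 % of complex with one exchanged.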